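At one temperature and over hours of run time, Q turns into X and X into J, while the vessel differs between the set-ups.

    G + E ⇌ G.E, settled at all times (K1 = 34000 M⁻¹)
    G + X → G + J (k2 = 0.88 M⁻¹ s⁻¹)
    Q → X (k3 = 1.9 × 10⁻⁴ s⁻¹)
    2 G ⇌ G2, settled at all times (K4 = 7.4 × 10⁵ M⁻¹)

| setting | noon | spring | midnight | winter |
|---|---|---|---|---|
| Q | 0.10 M | 0.10 M | 0.10 M (fed, over 1.20 h) | 0.10 M |
| G | 0.20 mM | 0.20 mM | 0.20 mM | 0.20 mM |
| E | 0.27 mM | 0.27 mM | 0.27 mM | 0.27 mM |
| remark | a single well-mixed tank run continuously and read at steady state, 1.5 h in it on average | a single well-mixed tank run continuously and read at steady state, 4.50 h in it on average | all but Q at the start; Q goes in evenly over 1.20 h, the run ends at 1.5 h | everything together in a closed stirred flask, run for 1.5 h |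
| time |  |  | 1.5 h | 1.5 h |

- two of one species on the left: rate k times its square, two consumed each time
- the stated concentrations are those of everything mixed, before any reaction; amounts are the same in each set-up
- the feed brings no volume worth counting
- run time (midnight): 1.5 h

- the set-up with the highest amount of X at the outlet or at the end, in percent of the Q put in ("none" if the first two lie within 2 percentage points) (noon / spring / midnight / winter / none)
- amount of X at the outlet or at the end, in percent of the Q put in, noon
- amount of X at the outlet or at the end, in percent of the Q put in, spring
- amount of X at the outlet or at the end, in percent of the Q put in, midnight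
- amount of X at the outlet or at the end, in percent of the Q put in, winter

1. X forms from Q with first-order constant 1.9 × 10⁻⁴ s⁻¹, which gives a formation time 1.46 h.

2. G comes out of its step unchanged, so X is lost in a pseudo-first-order way with constant 0.88 M⁻¹ s⁻¹ times c_G. Here c_G is free G, not the charge. Taken at the winter charge, X would have a half-life of 1.1 h by step 2 alone, close to the 1.0 h of Q.

3. The balance of catalyst is c_G + c_G.E + 2 times the concentration of G2. Putting the charge wholly into G2 gives a first c_G of 0.0116 mM, and with it c_G.E is 0.0765 mM. The remainder in G2 gives c_G = 0.00914 mM, and this free G is small in the balance.

4. The loss time of X is therefore 34.6 h. The loss ratio, formation time over loss time 0.0423, is small because the loss time is far longer.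

5. X is then the converted Q, less a small loss. A tank divides the conversion by one plus residence time over loss time. A flask loses the mean age of X over the loss time, with the mean age taken as half the mean time Q has had. This reckoning gives noon 48.5%, spring 66.8%, midnight 43.9% and winter 62.8%. The best set-up is spring.

6. The forecast, reckoned apart, names spring, with noon 48.5%, spring 66.7%, midnight 43.7% and winter 62.5%. Its grounds are that “the yield of X is governed mainly by how much Q has converted”.

The simulation gives spring as best, with noon 48.5%, spring 66.7%, midnight 43.7% and winter 62.5%. The mean residence of the spring tank, 4.50 h, is 3.08 formation times but 0.130 of a loss time, and c_Q in that tank stands at 0.0245 M. Left for 15.0 h, the winter flask holds X at 67.4% of the Q put in, where the loss ratio gives 67.6%.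

(The numbers come from no measurement, and the outcome is calculated.)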